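The north-west run ended with less product than the east run, 75% against 86% at 5.00 d, so I kept books on the substrate before asking about speed.

| flask | substrate | partner | scavenger | free catalyst | remark | time |
|---|---|---|---|---|---|---|
| north-west | 0.010 M | 0.0075 M (fed, over 25 h) | 0.012 M | 50 µM | run made earlier; the fed solution adds 0.10 times the starting volume |  |
| east | 0.010 M | 0.030 M (fed, over 25 h) | 0.012 M | 50 µM | run made earlier; the fed solution adds 0.10 times the starting volume |  |
| flask | 0.010 M | 0.0150 M (fed, over 25 h) | 0.0120 M | 50 µM | the fed solution adds 0.10 times the starting volume | 5.0 d |

| run | time / d | substrate / % | product / % |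
|---|---|---|---|
| north-west | 0.833 | 83 | 15 |
| north-west | 1.67 | 61 | 37 |
| north-west | 2.50 | 49 | 51 |
| north-west | 3.00 | 39 | 57 |
| north-west | 4.00 | 28 | 72 |
| north-west | 5.00 | 26 | 75 |
| east | 0.833 | 77 | 22 |
| east | 1.67 | 58 | 43 |
| east | 2.50 | 40 | 59 |
| east | 3.00 | 35 | 65 |
| east | 4.00 | 22 | 77 |
| east | 5.00 | 15 | 86 |

(each reading ± 1.5 percentage points)

- charges are per starting volume, the dose included; the dosed solution carries all of it
- the earlier runs were read with a standard deviation of 1.5 percentage points
- the earlier runs do not show how much of partner is bound; that part of a forecast is a guess

- part of the substrate that has reacted at 5.0 d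
- share of the unused partner that is free and not bound as idle adduct, at 5.0 d

The north-west charge holds 0.750 partner per substrate, and 74.0% of its substrate had gone by the last reading, so I booked one partner per substrate reacted. The entry I carried is the equivalents of partner per substrate charged, 1.50 for this flask; below one it is, on that booking, the ceiling on the reacted share.

This flask has more partner than substrate, so substrate is the limiting reagent. Its ledger has two columns: reacted, written as product and paid for with partner, and unreacted. The last east readings sum to 101%, so no third column showed there.

For the pace I took the east run, also above one equivalent at 3.00. At 5.00 d it read 15% of its substrate left, and I assumed this flask would keep the east pace, which gave me an estimate of 85.0% reacted in this flask. The books then left 43.3% of the partner charge unused. The readings do not show how that splits between free partner and idle adduct, so I committed to no share.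

The forecast said 84% reacted and 30% free, noting “Binding strength is not observed”.

The flask gave 84.8% reacted and 97.0% of the unused partner free, with 41.9% of the partner charge free beside 1.76 × 10⁻⁴ M of idle adduct at 5.00 d.

    partner + free catalyst → catalyst intermediate A (k = 1.20 M⁻¹ s⁻¹)
    catalyst intermediate A ⇌ released group + catalyst intermediate B (K = 0.0140 M, k = 0.00720 s⁻¹)
    substrate + catalyst intermediate B ⇌ catalyst intermediate C (K = 34.0 M⁻¹, k = 1.70 M⁻¹ s⁻¹)
    catalyst intermediate C ⇌ catalyst intermediate D (K = 0.250, k = 0.0190 s⁻¹)
    catalyst intermediate D → free catalyst + product (k = 0.0200 s⁻¹)
    partner + released group ⇌ idle adduct, settled at all times (K = 12000 M⁻¹)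
    scavenger + released group → scavenged by-product (k = 0.900 M⁻¹ s⁻¹)

Put through 1.50, the reacted share gives 43.5% of the partner charge unused at 5.0 d. For 50.0 d, with 100% reacted, it gives 33.3%, and by then the flask held 33.0% of its partner charge free. The same flask with 0.025 M of substrate has 0.600 equivalents, a ceiling of 60.0%, and it stood below that at 56.3%, with 0.427% of its partner free at 5.00 d.

The runs were generated by integration with made-up constants; the scatter is artificial.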